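The earlier runs and the new flask were computed for an exercise.

The midnight flask was heading for a leftover. At 90.0 s it held 53.6% of its starting material and was still falling, and the dawn run held 76.5% at 120 s. The two differ in reagent, 0.50 equiv against 0.25 equiv, and each came close to one starting material used per reagent charged, so reagent is the limiting reagent.

| setting | midnight | dawn | flask |
|---|---|---|---|
| starting material | 0.20 M | 0.20 M | 0.20 M |
| reagent | 0.50 equiv | 0.25 equiv | 0.500 equiv |
| remark | the very flask that is asked about, followed so far | run made earlier |  |
| time |  |  | 5.0 min |

| run | time / s | isomer of the product / % | target / % | starting material / % |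
|---|---|---|---|---|
| midnight | 25.0 | 8.0 | 13.7 | 67.9 |
| midnight | 50.0 | 10.2 | 10.4 | 59.6 |
| midnight | 60.0 | 11.1 | 8.5 | 57.2 |
| midnight | 90.0 | 11.4 | 5.3 | 53.6 |
| dawn | 15.0 | 3.2 | 7.0 | 87.9 |
| dawn | 40.0 | 4.2 | 6.8 | 79.6 |
| dawn | 80.0 | 5.9 | 3.8 | 75.9 |
| dawn | 120 | 6.1 | 0.1 | 76.5 |

(standard deviation of a reading: 0.5 percentage points)

- ratio of isomer of the product to target at 1.0 s
- ratio of isomer of the product to target at 20 s
- ratio of isomer of the product to target at 5.0 min



I reckoned three figures from the midnight readings. Isomer of the product took part of the starting material used by 90.0 s; the rest, a share of 75.4%, I took to have gone through target, which puts my ratio at 1.0 s near 0.326. The first reading, taken as one reagent meeting one starting material, gives a making constant of 0.0512 s⁻¹, the share of the charge turned per second if both stood at 0.20 M. Between 60.0 s and 90.0 s the three readings lost from their sum, and that loss per second, divided by the mean target, is a drain of 0.0314 s⁻¹.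

Target's half-life under that drain, 0.368 min, is shorter than 5.0 min. Late target should therefore stand where making meets drain (a steady state). I call this the hold-up, the making constant times target's share over the drain: 1.23. At 0.20 M, I took target as the hold-up times starting material left times reagent left, both as fractions of the starting material charged. I could not read the reagent left at 5.0 min, so I put no ratio there.

The forecast gave 0.34, 0.5 and 290, the last “very uncertain because the two rate constants are close”. The flask gives 0.316, 0.476 and 114.

    target → over-reaction product (k = 0.0320 s⁻¹)
    starting material + reagent ⇌ isomer of the product (K = 400 M⁻¹, k = 0.0620 M⁻¹ s⁻¹)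
    starting material + reagent ⇌ target (K = 32.0 M⁻¹, k = 0.200 M⁻¹ s⁻¹)

Without the step from target to over-reaction product, this flask's ratio at 5.0 min is 0.924 instead of 114. With the reagent actually left, the hold-up gives this flask 0.0935% target, and it stood at 0.115%. In the neighbour with 1.20 equiv, starting material was down to 1.75% and reagent to 18.1% of its charge, so the hold-up gives 0.469%, and target stood at 0.519%.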